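Remark on the chemistry: flavone numbering is used throughout (O1, C2, C3, C4 carbonyl, C4a, C5–C8, C8a; ring B C1'–C6'). C9 is the methylene on C3 and C10 is the stereocentre, whose oxygen is bonded to C2'. The four starting materials 1, 3, 9 and 17 are taken as commercial.

## Analysis of the target

The target is a tetracyclic flavone. Rings A and C form a 5-hydroxy-7-methoxychromone, ring B is a 4'-hydroxyphenyl group on C2, and a seven-membered oxepine (C2, C3, C9, C10, O, C2', C1') ties C3 to the 2'-oxygen of ring B. The only stereocentre is C10, which is S; it carries the ether oxygen and a 2-hydroperoxypropan-2-yl group, so it sits next to a fully substituted carbon. C6 carries an (E)-3-methylbut-1-enyl chain between the chelated 5-hydroxyl and the 7-methoxy group.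

The sensitive groups are the tertiary hydroperoxide (reduced by phosphines, boranes and low-valent metals, cleaved by acid), the styrene-type alkene, and two free phenols. Three things make the synthesis hard: closing a seven-membered ring between the pyranone and ring B; setting C10 next to a quaternary carbon; and introducing the hydroperoxide in the presence of a second alkene while the C6/C8 regiochemistry of ring A is controlled.

The strategy rests on the C2–C3 bond, which is common to the pyranone and the oxepine. C2 has the oxidation level of a ring B carboxylate and C3 is the α-carbon of a ring A aryl ketone, so the bond is a Claisen bond.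

## Retrosynthetic reasoning

**20 from 19.** The hydroperoxide and the 4'-phenol are unmasked last from their silyl derivatives, so that the free O–O–H group never meets a metal, a base or an organometallic reagent. The forward step only has to cleave two Si–O bonds under buffered fluoride.

**19 from 16 and 18.** The C6–alkenyl bond is cut next. The side chain has to arrive after the hydroperoxide, because a cobalt hydride process could not be trusted to tell the isopropenyl group from a conjugated C6 alkene. The coupling must therefore tolerate a silyl peroxide. A tin partner (18, made from 17) is chosen over a boron partner: it needs no base, so the peroxide stays capped, and tin, unlike boron, is not oxidised by a peroxide.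

**16 from 15.** The C6–I bond is cut to a ring A C–H. The chelated 5-hydroxyl is the only free phenol and directs the electrophile to its ortho position C6. The 4'-oxygen stays silylated so that ring B is less activated and shielded.

**15 from 14.** The C–O–O bond at the tertiary carbon is cut to the isopropenyl group. A cobalt-hydride hydrogen atom transfer gives the tertiary radical (Markovnikov) and dioxygen traps it. At this stage the isopropenyl group is the only reactive alkene, which is why this step precedes iodination and coupling.

**14 from 12 (through 13).** The O1–C2 bond of the pyranone is cut to a 1,3-diketone with an ortho phenol. Ring A is carried as a C2-symmetric 4-methoxy-2,6-bis(methoxymethoxy)phenyl ketone. Either liberated phenol then closes the pyranone and the other becomes the 5-hydroxyl. This avoids a late Lewis-acid O-demethylation, which the allylic aryl ether at C10 would not be expected to survive. One mild acid treatment has to remove both acetals and dehydrate.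

**12 from 11 (key disconnection).** The C2–C3 bond is cut, which opens the oxepine and leaves a ring A ketone and a ring B methyl benzoate joined by the C10 aryl ether. Cutting here is preferred because both partners are simple carbonyl compounds and the ketone has a single enolisable site. C10 is remote from the reacting centres, and the product is already the diketone needed for the pyranone. The forward reaction is a seven-membered Claisen ring closure.

**11 from 8 and 10.** The C10–O aryl ether bond is cut. A Mitsunobu etherification joins the secondary allylic alcohol 8 to the salicylate phenol 10 with inversion, so 8 must be R to give S in 11. Silylating 9 selectively at the non-chelated 4-hydroxyl gives 10. The tri(isopropyl)silyl group is chosen because it should survive lithium methoxide, the acid step and the iodination.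

**8 from 2 and 6.** The aryl–carbonyl bond is cut. Lithiation of 2 between its two acetal oxygens (aryllithium 7) and addition to lactone 6 gives the γ-hydroxy ketone directly. The lactone serves as acyl donor and as protection of the carbinol, so no separate protection and deprotection is needed.

**6 from 4, and 4 from 3.** The C10–H bond is traced to an oxazaborolidine-catalysed reduction of enone 4, in which the isopropenyl group is the large substituent; the hydroxy ester 5 lactonises. The enone comes from acylation of an isopropenyl organometallic by acid chloride 3. Acetal protection of 1 gives 2.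

## Alternatives that were turned down

**Alternative 1:** Ring B itself is disconnected at C1'–C2' and C5'–C6'. In the forward step an electron-rich 1-alkoxy-1,3-bis(silyloxy)diene unit, attached through the C10 oxygen, would add to an ethynyl group on C2 of a finished chromone and lose silanol. This builds ring B and the oxepine together and gives A1, the isopropenyl analogue of the target.
- For: two rings form in one step. The C10–O bond is made by acylating the carbinol, so no substitution at the stereocentre is needed. The tether and the polarity of the two partners fix the regiochemistry. On convergence this plan is stronger than the chosen one.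
- Against: the diene would have to be generated with base and a silylating agent next to a chromone that carries an alkynyl Michael acceptor. A cycloaddition whose tether becomes a seven-membered ring is entropically poor and has no close model. A1 also contains both the isopropenyl and the C6 alkene, so the final hydroperoxidation would have to select between them.
- Comparison: the chosen route gives up some convergence. In return its ring closure is a known reaction type, and each alkene is dealt with while it is the only one present.

**Alternative 2:** The pyranone is disconnected at C4–C4a. A carboxylic acid on C3 of a preformed benzoxepine would acylate a symmetric 3,5-dimethoxyphenoxy ring ortho to its oxygen, giving A2, which carries a quaternary ester on C10.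
- For: ring A is symmetric, so there is no regiochemical question in the acylation. No alkene is present, so acid and halogenation steps have no chemoselectivity problem. On that point it is stronger than the chosen route.
- Against: the acylation needs strongly acidic activation next to an enol aryl ether and a silyl ether. The 5-methoxy group must later be cleaved with a Lewis acid. The quaternary ester has to be degraded to the hydroperoxide by a radical decarboxylative oxygenation, which adds several delicate steps.
- Comparison: the chosen route also uses a symmetric ring A. It closes the pyranone under mild acid from a phenol already in place, and it reaches the hydroperoxide in one step from the isopropenyl group.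

**Alternative 3:** The oxepine is disconnected at C9–C10. The sodium enolate of an aryloxyacetyl oxazolidinone on the 2'-oxygen would displace bromide from a bromomethyl group on C3 of a complete flavone. This closes the ring and sets C10, giving A3.
- For: the flavone is made first by classical chemistry. The stereocentre is formed under auxiliary control and the diastereomers can be separated, a firmer handle on stereopurity than a catalytic reduction followed by an inversion.
- Against: in a seven-membered closure the tether decides which enolate face reaches the electrophile, so the usual auxiliary bias is not assured. The bromomethylchromone can also be attacked at C2, and the base can open the pyranone. In A3 the C10 hydrogen is α to an imide carbonyl and can epimerise. The imide then needs several steps to become the hydroperoxyisopropyl group, and the 5-methoxy group still has to be cleaved.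
- Comparison: the chosen route sets C10 in acyclic steps of known sense. C10 is never α to a carbonyl afterwards, and fewer operations follow the ring closure.

Key step: step 7

## Route

Step 1
Reactants: 1 5-methoxybenzene-1,3-diol (5-methoxyresorcinol)
Product: 2 1-methoxy-3,5-bis(methoxymethoxy)benzene
Conditions: MeOCH2Cl, iPr2NEt, CH2Cl2, 0 °C → rt
Reagents that add atoms: chloromethyl methyl ether, COCCl
Why: Williamson-type O-alkylation of both phenols with an α-chloro ether; the acetals later serve as the directing groups for lithiation and are acid-labile.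

Step 2
Reactants: 3 methyl 4-chloro-4-oxobutanoate
Product: 4 methyl 5-methyl-4-oxohex-5-enoate
Conditions: isopropenylmagnesium bromide (added slowly), CuI (10 mol %), THF, −78 °C
Reagents that add atoms: isopropenylmagnesium bromide, CC(=C)[Mg]Br
Why: Copper-catalysed acylation of a Grignard reagent; the acid chloride reacts far faster than the methyl ester or the ketone formed, and slow addition at −78 °C keeps the reagent away from the enone.

Step 3
Reactants: 4 methyl 5-methyl-4-oxohex-5-enoate
Product: 6 (5R)-5-(prop-1-en-2-yl)oxolan-2-one, via hydroxy ester 5 (not isolated)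
Conditions: (S)-1-methyl-3,3-diphenyltetrahydro-1H,3H-pyrrolo[1,2-c][1,3,2]oxazaborole (10 mol %), catecholborane, toluene, −78 °C; then p-TsOH (cat.), CH2Cl2, rt
Reagents that add atoms: none
Why: Corey–Bakshi–Shibata reduction; the isopropenyl group is the large substituent and the (S)-catalyst should deliver hydride to give the R carbinol (same sense as acetophenone to (R)-1-phenylethanol). The γ-hydroxy ester 5 then lactonises with acid. Catecholborane at −78 °C should spare the alkene and the ester.

Step 4
Reactants: 2 1-methoxy-3,5-bis(methoxymethoxy)benzene; 6 (5R)-5-(prop-1-en-2-yl)oxolan-2-one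
Product: 8 (4R)-4-hydroxy-1-[4-methoxy-2,6-bis(methoxymethoxy)phenyl]-5-methylhex-5-en-1-one, via aryllithium 7 (not isolated)
Conditions: 2, n-BuLi, THF, 0 °C; then 6, −78 °C; aq. NH4Cl
Reagents that add atoms: none
Why: Directed ortho-lithiation should occur at the carbon flanked by both acetal oxygens. Addition of the hindered aryllithium to the lactone stops at the lactolate, because the 2,6-disubstituted aryl ketone resists a second addition, and work-up releases the γ-hydroxy ketone. The carbinol centre is not touched.

Step 5
Reactants: 9 methyl 2,4-dihydroxybenzoate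
Product: 10 methyl 2-hydroxy-4-[tri(propan-2-yl)silyloxy]benzoate
Conditions: iPr3SiCl, imidazole, DMF, 0 °C → rt
Reagents that add atoms: chlorotri(propan-2-yl)silane, CC(C)[Si](Cl)(C(C)C)C(C)C
Why: Selective silylation of the 4-hydroxyl; the 2-hydroxyl is hydrogen-bonded to the ester and much less nucleophilic.

Step 6
Reactants: 8 (4R)-4-hydroxy-1-[4-methoxy-2,6-bis(methoxymethoxy)phenyl]-5-methylhex-5-en-1-one; 10 methyl 2-hydroxy-4-[tri(propan-2-yl)silyloxy]benzoate
Product: 11 methyl 2-{[(3S)-6-[4-methoxy-2,6-bis(methoxymethoxy)phenyl]-2-methyl-6-oxohex-1-en-3-yl]oxy}-4-[tri(propan-2-yl)silyloxy]benzoate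
Conditions: PPh3, diisopropyl azodicarboxylate, toluene, 0 °C → rt
Reagents that add atoms: none
Why: Mitsunobu etherification; the salicylate phenol is acidic enough to protonate the betaine and displaces the alkoxyphosphonium ion by SN2 with inversion, turning the R carbinol into the S aryl ether at C10. The allyl system is not cation-stabilised, so ionisation should not compete.

Step 7
Reactants: 11 methyl 2-{[(3S)-6-[4-methoxy-2,6-bis(methoxymethoxy)phenyl]-2-methyl-6-oxohex-1-en-3-yl]oxy}-4-[tri(propan-2-yl)silyloxy]benzoate
Product: 12 [(2S)-5-hydroxy-2-(prop-1-en-2-yl)-8-[tri(propan-2-yl)silyloxy]-2,3-dihydro-1-benzoxepin-4-yl][4-methoxy-2,6-bis(methoxymethoxy)phenyl]methanone (enol form of the 1,3-diketone)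
Conditions: LiN(SiMe3)2 (3 equiv), THF (0.01 M), −78 °C → rt; aq. NH4Cl
Reagents that add atoms: none
Why: LiN(SiMe3)2 deprotonates the only enolisable position, the C3 methylene next to the ring A ketone (the benzoate has no α-hydrogen); the lithium enolate adds through carbon to the ester carbonyl C2 and the tetrahedral intermediate expels methoxide. This is an intramolecular crossed Claisen (Dieckmann-type) condensation, the reaction type that converts 2-(3-acylpropoxy)benzoates into 1-benzoxepin-5-ones and that gives the 1,3-diketones of the Baker–Venkataraman flavone synthesis. The oxepine closes in the 7-(enolexo)-exo-trig mode; two ring atoms (C1', C2') are held cis on ring B and a third is the ether oxygen, which lowers the entropic cost of a seven-membered closure. No stereocentre is created: C3 ends as the sp2 carbon of the chelated enol. C10 is γ to the enolate carbon and has no acidic hydrogen, so it can neither epimerise nor be lost by β-elimination. Ring closure must beat intermolecular condensation; high dilution and excess base, which converts the product irreversibly into its diketonate, should secure this. C-acylation is expected over O-acylation because of the lithium counter-ion and the strain of the alternative nine-membered enol ester. The aryl silyl ether and the acetals should be inert to the amide base and to the lithium methoxide released.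

Step 8
Reactants: 12 [(2S)-5-hydroxy-2-(prop-1-en-2-yl)-8-[tri(propan-2-yl)silyloxy]-2,3-dihydro-1-benzoxepin-4-yl][4-methoxy-2,6-bis(methoxymethoxy)phenyl]methanone
Product: 14 (10S)-5-hydroxy-7-methoxy-10-(prop-1-en-2-yl)-4'-[tri(propan-2-yl)silyloxy]flavone bridged from C3 to O–C2' by C9H2–C10H, via bisphenol diketone 13 (not isolated)
Conditions: HCl (2 M), MeOH/THF, 45 °C
Reagents that add atoms: none
Why: Acid methanolysis removes both acetals; either of the two equivalent phenols of 13 then adds to the ring B carbonyl (C2) and water is lost (cyclodehydration of a 2-hydroxyaryl 1,3-diketone), closing the pyranone and leaving the other phenol as the chelated 5-hydroxyl. The aryl silyl ether and the non-ionising allylic ether should survive dilute acid at this temperature.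

Step 9
Reactants: 14 (10S)-5-hydroxy-7-methoxy-10-(prop-1-en-2-yl)-4'-[tri(propan-2-yl)silyloxy]flavone bridged from C3 to O–C2' by C9H2–C10H
Product: 15 (10S)-5-hydroxy-7-methoxy-10-[2-(triethylsilylperoxy)propan-2-yl]-4'-[tri(propan-2-yl)silyloxy]flavone with the same C3–C9–C10–O–C2' bridge
Conditions: Co(acac)2 (20 mol %), Et3SiH, O2 (1 atm), ClCH2CH2Cl, rt
Reagents that add atoms: dioxygen, O=O; triethylsilane, CC[SiH](CC)CC
Why: Isayama–Mukaiyama hydroperoxysilylation; a cobalt hydride transfers a hydrogen atom to the terminal carbon of the 1,1-disubstituted alkene, dioxygen traps the tertiary radical much faster than it can fragment, and the peroxide is capped by silicon. The tetrasubstituted, electron-poor C2=C3 bond is inert. The higher catalyst loading allows for cobalt bound by the 5-hydroxy-4-keto unit.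

Step 10
Reactants: 15 (10S)-5-hydroxy-7-methoxy-10-[2-(triethylsilylperoxy)propan-2-yl]-4'-[tri(propan-2-yl)silyloxy]flavone with the C3–C9–C10–O–C2' bridge
Product: 16 (10S)-5-hydroxy-6-iodo-7-methoxy-10-[2-(triethylsilylperoxy)propan-2-yl]-4'-[tri(propan-2-yl)silyloxy]flavone with the same bridge
Conditions: BnMe3N·ICl2 (1.05 equiv), CaCO3, CH2Cl2/MeOH, rt
Reagents that add atoms: benzyltrimethylammonium dichloroiodate, C[N+](C)(C)Cc1ccccc1.Cl[I-]Cl
Why: Electrophilic aromatic iodination; in 5-hydroxy-7-methoxyflavones the chelated 5-hydroxyl directs this reagent to its ortho position C6, ring A is more electron-rich than the silyl-shielded ring B, and CaCO3 removes the HCl formed so the silyl peroxide is not solvolysed.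

Step 11
Reactants: 17 3-methylbut-1-yne
Product: 18 tributyl[(1E)-3-methylbut-1-en-1-yl]stannane
Conditions: Bu3SnH, Pd2(dba)3 (cat.), Cy3P·HBF4 (cat.), iPr2NEt, CH2Cl2, 0 °C
Reagents that add atoms: tributylstannane, CCCC[SnH](CCCC)CCCC
Why: Palladium-catalysed hydrostannation; syn addition with the bulky phosphine places tin on the terminal carbon, away from the branched substituent, and should give the E-alkenylstannane.

Step 12
Reactants: 16 (10S)-5-hydroxy-6-iodo-7-methoxy-10-[2-(triethylsilylperoxy)propan-2-yl]-4'-[tri(propan-2-yl)silyloxy]flavone with the C3–C9–C10–O–C2' bridge; 18 tributyl[(1E)-3-methylbut-1-en-1-yl]stannane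
Product: 19 (10S)-5-hydroxy-7-methoxy-6-[(1E)-3-methylbut-1-en-1-yl]-10-[2-(triethylsilylperoxy)propan-2-yl]-4'-[tri(propan-2-yl)silyloxy]flavone with the same bridge
Conditions: Pd2(dba)3 (5 mol %), AsPh3 (20 mol %), DMF, 40 °C, dark
Reagents that add atoms: none
Why: Stille coupling of an aryl iodide with retention of alkene geometry; the conditions are neutral and free of phosphine and base, so the hindered tertiary silyl peroxide is neither reduced nor unmasked, and tin, unlike boron, is not oxidised by a peroxide.

Step 13
Reactants: 19 (10S)-5-hydroxy-7-methoxy-6-[(1E)-3-methylbut-1-en-1-yl]-10-[2-(triethylsilylperoxy)propan-2-yl]-4'-[tri(propan-2-yl)silyloxy]flavone with the C3–C9–C10–O–C2' bridge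
Product: 20 (10S)-5,4'-dihydroxy-10-(2-hydroperoxypropan-2-yl)-7-methoxy-6-[(1E)-3-methylbut-1-en-1-yl]flavone with the C3–C9–C10–O–C2' bridge (CNP0171472.1)
Conditions: Bu4NF, AcOH, THF, 0 °C
Reagents that add atoms: none
Why: Fluoride cleaves the aryl O–Si and the peroxy O–Si bonds; acetic acid buffering keeps the hydroperoxide and the phenols protonated, and C10 and the E-alkene are unaffected.

## Compound list

1 | 5-methoxybenzene-1,3-diol | COc1cc(O)cc(O)c1 | starting material
2 | 1-methoxy-3,5-bis(methoxymethoxy)benzene | COCOc1cc(OC)cc(OCOC)c1 | intermediate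
3 | methyl 4-chloro-4-oxobutanoate | COC(=O)CCC(Cl)=O | starting material
4 | methyl 5-methyl-4-oxohex-5-enoate | COC(=O)CCC(=O)C(C)=C | intermediate
5 | methyl (4R)-4-hydroxy-5-methylhex-5-enoate (not isolated) | COC(=O)CC[C@@H](O)C(C)=C | intermediate
6 | (5R)-5-(prop-1-en-2-yl)oxolan-2-one | O=C1CC[C@H](C(C)=C)O1 | intermediate
7 | [4-methoxy-2,6-bis(methoxymethoxy)phenyl]lithium (not isolated) | [Li]c1c(OCOC)cc(OC)cc1OCOC | intermediate
8 | (4R)-4-hydroxy-1-[4-methoxy-2,6-bis(methoxymethoxy)phenyl]-5-methylhex-5-en-1-one | COCOc1cc(OC)cc(OCOC)c1C(=O)CC[C@@H](O)C(C)=C | intermediate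
9 | methyl 2,4-dihydroxybenzoate | COC(=O)c1ccc(O)cc1O | starting material
10 | methyl 2-hydroxy-4-[tri(propan-2-yl)silyloxy]benzoate | COC(=O)c1ccc(O[Si](C(C)C)(C(C)C)C(C)C)cc1O | intermediate
11 | methyl 2-{[(3S)-6-[4-methoxy-2,6-bis(methoxymethoxy)phenyl]-2-methyl-6-oxohex-1-en-3-yl]oxy}-4-[tri(propan-2-yl)silyloxy]benzoate | COC(=O)c1ccc(O[Si](C(C)C)(C(C)C)C(C)C)cc1O[C@H](C(C)=C)CCC(=O)c1c(OCOC)cc(OC)cc1OCOC | intermediate
12 | [(2S)-5-hydroxy-2-(prop-1-en-2-yl)-8-[tri(propan-2-yl)silyloxy]-2,3-dihydro-1-benzoxepin-4-yl][4-methoxy-2,6-bis(methoxymethoxy)phenyl]methanone | OC1=C(C(=O)c2c(OCOC)cc(OC)cc2OCOC)C[C@@H](C(C)=C)Oc2cc(O[Si](C(C)C)(C(C)C)C(C)C)ccc12 | intermediate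
13 | (2,6-dihydroxy-4-methoxyphenyl)[(2S)-5-hydroxy-2-(prop-1-en-2-yl)-8-[tri(propan-2-yl)silyloxy]-2,3-dihydro-1-benzoxepin-4-yl]methanone (not isolated) | OC1=C(C(=O)c2c(O)cc(OC)cc2O)C[C@@H](C(C)=C)Oc2cc(O[Si](C(C)C)(C(C)C)C(C)C)ccc12 | intermediate
14 | (10S)-5-hydroxy-7-methoxy-10-(prop-1-en-2-yl)-4'-[tri(propan-2-yl)silyloxy]flavone, C3–C9H2–C10H–O–C2' bridged | COc1cc2oc3c(c(=O)c2c(O)c1)C[C@@H](C(C)=C)Oc1cc(O[Si](C(C)C)(C(C)C)C(C)C)ccc1-3 | intermediate
15 | (10S)-5-hydroxy-7-methoxy-10-[2-(triethylsilylperoxy)propan-2-yl]-4'-[tri(propan-2-yl)silyloxy] bridged flavone | COc1cc2oc3c(c(=O)c2c(O)c1)C[C@@H](C(C)(C)OO[Si](CC)(CC)CC)Oc1cc(O[Si](C(C)C)(C(C)C)C(C)C)ccc1-3 | intermediate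
16 | (10S)-5-hydroxy-6-iodo-7-methoxy-10-[2-(triethylsilylperoxy)propan-2-yl]-4'-[tri(propan-2-yl)silyloxy] bridged flavone | COc1cc2oc3c(c(=O)c2c(O)c1I)C[C@@H](C(C)(C)OO[Si](CC)(CC)CC)Oc1cc(O[Si](C(C)C)(C(C)C)C(C)C)ccc1-3 | intermediate
17 | 3-methylbut-1-yne | CC(C)C#C | starting material
18 | tributyl[(1E)-3-methylbut-1-en-1-yl]stannane | CCCC[Sn](CCCC)(CCCC)/C=C/C(C)C | intermediate
19 | (10S)-5-hydroxy-7-methoxy-6-[(1E)-3-methylbut-1-en-1-yl]-10-[2-(triethylsilylperoxy)propan-2-yl]-4'-[tri(propan-2-yl)silyloxy] bridged flavone | COc1cc2oc3c(c(=O)c2c(O)c1/C=C/C(C)C)C[C@@H](C(C)(C)OO[Si](CC)(CC)CC)Oc1cc(O[Si](C(C)C)(C(C)C)C(C)C)ccc1-3 | intermediate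
20 | (10S)-5,4'-dihydroxy-10-(2-hydroperoxypropan-2-yl)-7-methoxy-6-[(1E)-3-methylbut-1-en-1-yl] bridged flavone (CNP0171472.1) | COc1cc2oc3c(c(=O)c2c(O)c1/C=C/C(C)C)C[C@@H](C(C)(C)OO)Oc1cc(O)ccc1-3 | target

## Step count and least certain steps

Total: 13 steps. Longest linear sequence: 10 steps (steps 2, 3, 4, 6, 7, 8, 9, 10, 12, 13, from 3 to 20); steps 1, 5 and 11 are one-step side branches.

**Step 7 (key step).** The most likely failure is slow acyl substitution: the benzoate carries two oxygen donors (ortho and para), so the enolate may be quenched by proton transfer or condense intermolecularly before the ring closes. Fallback, from 11 back to 12: the methyl ester is cleaved with Me3SnOH in ClCH2CH2Cl to carboxylic acid F1. The acid is converted with 1H-benzotriazole and a carbodiimide into N-acylbenzotriazole F2. Soft enolisation of the ketone with MgBr2·OEt2 and iPr2NEt in dilute CH2Cl2 then brings about C-acylation by the activated acyl donor and gives 12. This raises the electrophilicity of C2 and replaces the hard lithium enolate by a chelated magnesium enolate.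

**Step 6.** Substitution at a hindered secondary allylic carbinol by a hydrogen-bonded, weakly nucleophilic phenol may be slow. Elimination to the diene, allylic transposition, capture of the activated carbinol by the ketone oxygen, or partial loss of configuration through an ion pair could then take over. Fallback, from 8 back to 11: the alcohol is converted with MsCl and Et3N at −20 °C into mesylate F3, which is displaced by the cesium phenoxide of 10 (Cs2CO3, DMF). The displacement is SN2 with the same inversion, and the free phenoxide is a better nucleophile than the phenol under redox-condensation conditions.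

**Step 12.** Zerovalent palladium may cleave or reduce the O–O–Si unit, or transmetalation at the doubly ortho-substituted iodide may be too slow at a temperature the silyl peroxide tolerates. Fallback, from 16 back to 20:
- The triethylsilyl group is removed with aqueous AcOH in THF to give hydroperoxide F4.
- F4 is capped with 2-methoxypropene and pyridinium p-toluenesulfonate as the base-stable peroxyketal F5.
- Alkyne 17 is hydroborated with pinacolborane (Cp2Zr(H)Cl cat.) to alkenylboronate F6.
- Suzuki–Miyaura coupling of F5 with F6 (Pd2(dba)3, AsPh3, K3PO4, THF/H2O, 50 °C) gives peroxyketal F7.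
- Aqueous AcOH releases hydroperoxide F8, and Bu4NF/AcOH removes the aryl silyl ether to give 20.

A fully substituted dialkyl peroxide tolerates base and cannot transfer oxygen to boron.

**Step 10.** Site control may be lost, with attack at C8 (para to the 5-hydroxyl) or at C5' of ring B, or the silyl peroxide may be solvolysed by HCl that is not buffered fast enough. Fallback, from 15 back to 19, bypassing steps 10 to 12:
- Ortho-formylation through the magnesium phenoxide (MgCl2, Et3N, paraformaldehyde, MeCN, 70 °C) can only reach C6 and gives aldehyde F9.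
- 1-Phenyl-1H-tetrazole-5-thiol is alkylated with 1-bromo-2-methylpropane (K2CO3, acetone) to sulfide F10, which is oxidised with H2O2 and (NH4)6Mo7O24·4H2O to sulfone F11.
- Julia–Kocienski olefination of F9 with F11 and KN(SiMe3)2 (excess, THF, −78 °C) should give the E-alkene 19.

## Further compounds

F1 | step 7 | 2-{[(3S)-6-[4-methoxy-2,6-bis(methoxymethoxy)phenyl]-2-methyl-6-oxohex-1-en-3-yl]oxy}-4-[tri(propan-2-yl)silyloxy]benzoic acid | OC(=O)c1ccc(O[Si](C(C)C)(C(C)C)C(C)C)cc1O[C@H](C(C)=C)CCC(=O)c1c(OCOC)cc(OC)cc1OCOC
F2 | step 7 | (4S)-4-{[2-(1H-benzotriazol-1-ylcarbonyl)-5-[tri(propan-2-yl)silyloxy]phenyl]oxy}-1-[4-methoxy-2,6-bis(methoxymethoxy)phenyl]-5-methylhex-5-en-1-one | O=C(n1nnc2ccccc12)c1ccc(O[Si](C(C)C)(C(C)C)C(C)C)cc1O[C@H](C(C)=C)CCC(=O)c1c(OCOC)cc(OC)cc1OCOC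
F3 | step 6 | (3R)-6-[4-methoxy-2,6-bis(methoxymethoxy)phenyl]-2-methyl-6-oxohex-1-en-3-yl methanesulfonate | COCOc1cc(OC)cc(OCOC)c1C(=O)CC[C@@H](OS(C)(=O)=O)C(C)=C
F4 | step 12 | (10S)-10-(2-hydroperoxypropan-2-yl)-5-hydroxy-6-iodo-7-methoxy-4'-[tri(propan-2-yl)silyloxy] bridged flavone | COc1cc2oc3c(c(=O)c2c(O)c1I)C[C@@H](C(C)(C)OO)Oc1cc(O[Si](C(C)C)(C(C)C)C(C)C)ccc1-3
F5 | step 12 | (10S)-5-hydroxy-6-iodo-7-methoxy-10-{2-[(2-methoxypropan-2-yl)peroxy]propan-2-yl}-4'-[tri(propan-2-yl)silyloxy] bridged flavone | COc1cc2oc3c(c(=O)c2c(O)c1I)C[C@@H](C(C)(C)OOC(C)(C)OC)Oc1cc(O[Si](C(C)C)(C(C)C)C(C)C)ccc1-3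
F6 | step 12 | 4,4,5,5-tetramethyl-2-[(1E)-3-methylbut-1-en-1-yl]-1,3,2-dioxaborolane | CC(C)/C=C/B1OC(C)(C)C(C)(C)O1
F7 | step 12 | (10S)-5-hydroxy-7-methoxy-10-{2-[(2-methoxypropan-2-yl)peroxy]propan-2-yl}-6-[(1E)-3-methylbut-1-en-1-yl]-4'-[tri(propan-2-yl)silyloxy] bridged flavone | COc1cc2oc3c(c(=O)c2c(O)c1/C=C/C(C)C)C[C@@H](C(C)(C)OOC(C)(C)OC)Oc1cc(O[Si](C(C)C)(C(C)C)C(C)C)ccc1-3
F8 | step 12 | (10S)-10-(2-hydroperoxypropan-2-yl)-5-hydroxy-7-methoxy-6-[(1E)-3-methylbut-1-en-1-yl]-4'-[tri(propan-2-yl)silyloxy] bridged flavone | COc1cc2oc3c(c(=O)c2c(O)c1/C=C/C(C)C)C[C@@H](C(C)(C)OO)Oc1cc(O[Si](C(C)C)(C(C)C)C(C)C)ccc1-3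
F9 | step 10 | (10S)-6-formyl-5-hydroxy-7-methoxy-10-[2-(triethylsilylperoxy)propan-2-yl]-4'-[tri(propan-2-yl)silyloxy] bridged flavone | COc1cc2oc3c(c(=O)c2c(O)c1C=O)C[C@@H](C(C)(C)OO[Si](CC)(CC)CC)Oc1cc(O[Si](C(C)C)(C(C)C)C(C)C)ccc1-3
F10 | step 10 | 5-[(2-methylpropyl)sulfanyl]-1-phenyl-1H-tetrazole | CC(C)CSc1nnnn1-c1ccccc1
F11 | step 10 | 5-[(2-methylpropyl)sulfonyl]-1-phenyl-1H-tetrazole | CC(C)CS(=O)(=O)c1nnnn1-c1ccccc1
A1 | alternative 1 | (10S)-5,4'-dihydroxy-7-methoxy-6-[(1E)-3-methylbut-1-en-1-yl]-10-(prop-1-en-2-yl) bridged flavone | COc1cc2oc3c(c(=O)c2c(O)c1/C=C/C(C)C)C[C@@H](C(C)=C)Oc1cc(O)ccc1-3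
A2 | alternative 2 | methyl 2-{(10S)-5,7-dimethoxy-4'-[tri(propan-2-yl)silyloxy] bridged flavon-10-yl}-2-methylpropanoate | COc1cc(OC)c2c(c1)oc1c(c2=O)C[C@@H](C(C)(C)C(=O)OC)Oc2cc(O[Si](C(C)C)(C(C)C)C(C)C)ccc2-1
A3 | alternative 3 | (10S)-10-{[(4R)-4-benzyl-2-oxo-1,3-oxazolidin-3-yl]carbonyl}-4'-(tert-butyldimethylsilyloxy)-5,7-dimethoxy bridged flavone | COc1cc(OC)c2c(c1)oc1c(c2=O)C[C@@H](C(=O)N2[C@H](Cc3ccccc3)COC2=O)Oc2cc(O[Si](C)(C)C(C)(C)C)ccc2-1
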